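Begin with the easy step: at 40.0 s the alder run shows 55.5% free monomer and 44.5% monomer in chains, together 100%, so what leaves one column arrives in the other, and one column will do.

- alder: free monomer 14 mM; initiator 28 µM; the very flask that is asked about, followed so far
- flask: free monomer 14 mM; initiator 28 µM; time 6.0 min
- alder (time / s: monomer in chains / %, free monomer / %): 20.0: 26.0, 74.2; 40.0: 44.5, 55.5; 50.0: 51.6, 48.2; 80.0: 66.5, 32.9

(standard deviation of a reading: 0.3 percentage points)
1. average number of monomer units in a chain (living and dead chains, two that joined counted as one) at 6.0 min
2. part of the free monomer that has reacted at 6.0 min
- the average divides the monomer in chains by the number of chains, living and dead together; two radicals that join make one chain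
- the earlier runs do not show the number of chains; that part of a forecast is a guess

Anna and Ben argue at the board over this flask. Anna holds that c(free monomer) falls pseudo-first-order with one constant: the first 40.0 s of the alder run give 0.0147 /s, and at 6.0 min that leaves 0.500% of the charge.

Ben objects that the next 40.0 s give 0.0131 /s, less than hers, as one expects if the growing radicals thin out. The two constants belong to the middles of their stretches, 40.0 s apart, so he lets the constant shrink exponentially at 0.00297 /s. Then he replaces the falling curve by one mid-run constant standing in for its mean, the value at half the asked time, 0.00916 /s. That leaves 3.70%, so 96.3% has reacted. Integrating his curve properly leaves 3.16%, so the shortcut costs 0.54 percentage points. The readings do not show the number of chains, so for both of them the chain length stays a guess.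

The forecast stands at 96.5% and 600 units, its chain part being, in its words, “This part is a guess”. The flask gives 96.0% reacted and 515 units per chain, with 4.0% free monomer left at 6.00 min, which is near Ben's mid-run 3.70% and more than Anna's 0.500%.

    initiator → 2 initiating radical (k = 0.00740 /s)
    free monomer + initiating radical → growing radical + monomer in chains (k = 7.70 × 10⁶ /M/s)
    free monomer + growing radical → monomer in chains + growing radical, rate k3*[growing radical]*[free monomer] (k = 50000 /M/s)
    2 growing radical → dead chain (k = 2.00 × 10⁶ /M/s)

Anna's view serves for the early stretch from which she took her constant: at 0.600 min it leaves 58.9%, and the flask holds 58.5%. Read back, the flask's own mean constant is 0.00894 /s, beside the mid-run 0.00916 /s. Now take the neighbour flask, charged with 0.070 mM initiator and otherwise alike. If radicals balance between being made and pairing, then with the time and all else held the constant goes with the square root of the initiator charged, becoming 0.0145 /s, which leaves 0.541% free monomer. That neighbour flask holds 0.52%, and its chains average 214 units, fewer than in the first flask.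

The numbers in the tables were computed with made-up constants; noise was put on by code.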